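## Retrosynthetic overview

- Flavone locants are used with the unit in brackets: unit 1 is the 5-hydroxy-7-methoxy-6-methylflavone, unit 2 is the apigenin half, and the two are joined C3'(1)–C8(2). The plan rests on ring A of unit 2, a phloroglucinol ring whose three oxygens have different roles (O1 on C8a beside the aryl-bearing C8, OH on C7 on the other side of C8, OH on C5). This ring is therefore built from open-chain carbons so that the three oxygens arrive as OH, OSi(i-Pr)3 and OEt.
- Endgame: BCl3 dealkylation. Ring C(1) is opened at O1(1)–C2(1) to a chalcone, which is cut at C2(1)=C3(1) into a flavone aldehyde (unit 2 plus ring B(1)) and a 2-hydroxy-4,6-dimethoxy-5-methylacetophenone. The acetophenone comes from 2,6-dimethoxytoluene by C–H borylation/oxidation and C-acetylation.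
- Ring C(2) is opened at O1(2)–C2(2) to an o-hydroxyaryl ynone. The ynone is cut at C3(2)–C4(2) (aryl acetylide) and at C4(2)–C4a(2) (formylation directed by the C8a hydroxyl).
- Ring A(2) is cut by a vinylketene/siloxyalkyne benzannulation into 3-ethoxycyclobutenone (C8a, C4a, C5, C6) and an aryl siloxyalkyne (C8, C7). The crowded C3'(1)–C8(2) bond is thus only an aryl–alkyne bond, obtained from a salicylate ester through a Kowalski ynolate.
- Ring order: rings B(1), B(2) and A(1) are bought. Ring A(2) forms in step 4, ring C(2) in step 8 and ring C(1) in step 14.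

Key step: step 4

Assumption: 3-ethoxycyclobut-2-en-1-one is taken as purchasable, and the C3'(1)–C8(2) axis, which carries no descriptor in the target, is treated as stereochemically undefined.

## Route

Step 1
Reactants: 1 methyl 5-formyl-2-hydroxybenzoate
Product: 2 methyl 2-(benzyloxy)-5-formylbenzoate
Conditions: BnBr, K2CO3, DMF, 60 °C
Reagents that add atoms: benzyl bromide, BrCc1ccccc1
Why: Williamson ether synthesis, in which the phenoxide of 1 is alkylated on oxygen by the benzylic bromide while the ester and the non-enolisable aldehyde are inert to K2CO3.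

Step 2
Reactants: 2 methyl 2-(benzyloxy)-5-formylbenzoate
Product: 3 methyl 2-(benzyloxy)-5-(1,3-dioxolan-2-yl)benzoate
Conditions: HOCH2CH2OH, p-TsOH·H2O (cat.), toluene, Dean–Stark, reflux
Reagents that add atoms: ethylene glycol, OCCO
Why: Acid-catalysed acetalisation with azeotropic water removal masks the aldehyde, the only group that would compete with the ester for the carbanions of step 3, and leaves ester and benzyl ether alone.

Step 3
Reactants: 3 methyl 2-(benzyloxy)-5-(1,3-dioxolan-2-yl)benzoate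
Product: 6 [2-(benzyloxy)-5-(1,3-dioxolan-2-yl)phenyl]ethynyl triisopropylsilyl ether, via lithium dibromoenolate 4 (not isolated), via lithium ynolate 5 (not isolated)
Conditions: CH2Br2, LiTMP (lithium 2,2,6,6-tetramethylpiperidide), THF, −78 °C; LiN(SiMe3)2, −78 °C; n-BuLi (titrated), −78 °C → rt; i-Pr3SiOTf, −78 → 0 °C; aq NaHCO3
Reagents that add atoms: dibromomethane, BrCBr; triisopropylsilyl trifluoromethanesulfonate, CC(C)[Si](OS(=O)(=O)C(F)(F)F)(C(C)C)C(C)C; lithium bis(trimethylsilyl)amide, [Li]N([Si](C)(C)C)[Si](C)(C)C (its lithium stays only in 4 and 5)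
Why: Kowalski ester homologation stopped at the ynolate, in which LiCHBr2 is acylated by the ester, the amide base gives dibromoenolate 4, bromine–lithium exchange triggers the 1,2-aryl shift of the carbenoid to ynolate 5, and the bulky silyl triflate caps oxygen rather than carbon, the acetal being base-stable.

Step 4
Reactants: 6 [2-(benzyloxy)-5-(1,3-dioxolan-2-yl)phenyl]ethynyl triisopropylsilyl ether; 7 3-ethoxycyclobut-2-en-1-one
Product: 12 2-[2-(benzyloxy)-5-(1,3-dioxolan-2-yl)phenyl]-5-ethoxy-3-(triisopropylsilyloxy)phenol, via vinylketene 8 (not isolated), via vinylcyclobutenone 9 (not isolated), via dienylketene 10 (not isolated), via cyclohexadienone 11 (not isolated)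
Conditions: 7 (1.3 equiv), degassed toluene (0.4 M), sealed tube, 110 °C, then 145 °C
Reagents that add atoms: none
Why: Heat opens 7 by 4π electrocyclic cleavage of its C1–C4 bond to vinylketene 8, and the aryl-bearing carbon of 6 attacks the ketene carbonyl carbon in a [2+2] cycloaddition that gives 9 and forms C8(2)–C8a(2) and C6(2)–C7(2). Vinylcyclobutenone 9 opens reversibly (4π) to dienylketene 10, whose isomer with the ethoxyvinyl group turned toward the ketene closes ring A of unit 2 by 6π electrocyclisation (re-forming C4a(2)–C8a(2)) to dienone 11, and tautomerisation to phenol 12 makes the cascade irreversible. This is the Danheiser benzannulation, known for cyclobutenones and triisopropylsiloxyalkynes as a route to resorcinol monosilyl ethers of the same substitution pattern; the present pair differs only in its substituents, and the vinylogous-ester character of 7 is the reason for the second, hotter stage. Regiochemistry is the one selectivity at stake: the aryl group has to end up next to the new hydroxyl, which follows because oxygen donation makes the distal, aryl-bearing alkyne carbon the nucleophile and the ketene sp carbon is the only strong electrophile present. No stereocentre is kept, since the sp3 carbon of 9 vanishes on ring opening and the biaryl axis is undefined in the target. The neutral, reagent-free medium spares acetal, benzyl ether and silyl ether, and ring A is delivered with OH on C8a, OSi(i-Pr)3 on C7 and OEt on C5.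

Step 5
Reactants: 12 2-[2-(benzyloxy)-5-(1,3-dioxolan-2-yl)phenyl]-5-ethoxy-3-(triisopropylsilyloxy)phenol
Product: 14 3-[2-(benzyloxy)-5-(1,3-dioxolan-2-yl)phenyl]-6-ethoxy-2-hydroxy-4-(triisopropylsilyloxy)benzaldehyde, via hydroxymethylphenol 13 (not isolated)
Conditions: MgCl2 (anhydrous), Et3N, (CH2O)n, MeCN, reflux; pH 5 buffer work-up
Reagents that add atoms: paraformaldehyde (as formaldehyde), C=O
Why: Magnesium-mediated ortho-formylation (Casnati–Skattebøl reaction), in which the magnesium phenoxide delivers formaldehyde to C4a(2), the only free position ortho to the free hydroxyl, and a second formaldehyde oxidises the alkoxide of 13 by hydride transfer, while C6(2) lies between two capped oxygens and the basic medium with buffered work-up spares silyl ether and acetal.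

Step 6
Reactants: 14 3-[2-(benzyloxy)-5-(1,3-dioxolan-2-yl)phenyl]-6-ethoxy-2-hydroxy-4-(triisopropylsilyloxy)benzaldehyde; 15 1-(benzyloxy)-4-ethynylbenzene
Product: 17 rac-1-{3-[2-(benzyloxy)-5-(1,3-dioxolan-2-yl)phenyl]-6-ethoxy-2-hydroxy-4-(triisopropylsilyloxy)phenyl}-3-[4-(benzyloxy)phenyl]prop-2-yn-1-ol, via lithium acetylide 16 (not isolated)
Conditions: 15 (3.0 equiv), n-BuLi (2.8 equiv), THF, −78 °C; then 14, −78 → 0 °C; H2O
Reagents that add atoms: n-butyllithium, [Li]CCCC (its lithium stays only in 16)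
Why: 1,2-Addition of a lithium acetylide to an unprotected salicylaldehyde, a known operation when excess acetylide is used (one equivalent is spent on the phenol), and the new carbinol centre forms as a racemate that is erased in step 7.

Step 7
Reactants: 17 rac-propargylic alcohol
Product: 18 1-{3-[2-(benzyloxy)-5-(1,3-dioxolan-2-yl)phenyl]-6-ethoxy-2-hydroxy-4-(triisopropylsilyloxy)phenyl}-3-[4-(benzyloxy)phenyl]prop-2-yn-1-one
Conditions: MnO2 (activated), CH2Cl2, rt
Reagents that add atoms: none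
Why: Chemoselective MnO2 oxidation of a doubly activated (benzylic and propargylic) alcohol under neutral conditions leaves acetal, silyl ether and benzyl ethers untouched and gives an ynone whose phenol is hydrogen-bonded to the new carbonyl.

Step 8
Reactants: 18 o-hydroxyaryl ynone
Product: 19 8-[2-(benzyloxy)-5-(1,3-dioxolan-2-yl)phenyl]-2-[4-(benzyloxy)phenyl]-5-ethoxy-7-(triisopropylsilyloxy)-4H-chromen-4-one
Conditions: DMAP (20 mol %), DMF, 40 °C
Reagents that add atoms: none
Why: Nucleophile-catalysed 6-endo-dig cyclisation of an o-hydroxyaryl ynone, in which DMAP adds to the alkyne terminus C2(2) and the C8a oxygen displaces it by addition–elimination, steering closure to the flavone and away from the 5-exo aurone, and because only the C8a hydroxyl is free the 8-aryl isomer is the only one possible.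

Step 9
Reactants: 19 7-silyloxyflavone
Product: 21 7-(benzyloxy)-8-[2-(benzyloxy)-5-(1,3-dioxolan-2-yl)phenyl]-2-[4-(benzyloxy)phenyl]-5-ethoxy-4H-chromen-4-one, via cesium phenoxide 20 (not isolated)
Conditions: CsF, BnBr, DMF, rt
Reagents that add atoms: benzyl bromide, BrCc1ccccc1; cesium fluoride, [Cs+].[F-] (its cesium stays only in 20)
Why: Fluoride-induced desilylation with Williamson benzylation of the phenoxide in the same flask exchanges the 7-silyl ether, a vinylogous silyl ester that would not outlast the KOH of step 13, for a benzyl group that leaves with the others in step 15.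

Step 10
Reactants: 21 flavone acetal
Product: 22 4-(benzyloxy)-3-{7-(benzyloxy)-2-[4-(benzyloxy)phenyl]-5-ethoxy-4-oxo-4H-chromen-8-yl}benzaldehyde
Conditions: 1 M HCl, THF, rt
Reagents that add atoms: water, O
Why: Acid-catalysed acetal hydrolysis of an electron-rich aryl dioxolane is fast at room temperature, where the flavone and the aryl benzyl and ethyl ethers are stable.

Step 11
Reactants: 23 2,6-dimethoxytoluene
Product: 25 3,5-dimethoxy-4-methylphenol, via arylboronate 24 (not isolated)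
Conditions: [Ir(OMe)(cod)]2 (1.5 mol %), 4,4'-di-tert-butyl-2,2'-bipyridine (3 mol %), B2pin2 (0.6 equiv), THF, 80 °C; then aq NaOH, 30% H2O2, 0 °C → rt; dilute acid
Reagents that add atoms: hydrogen peroxide, OO; bis(pinacolato)diboron, CC1(C)OB(OC1(C)C)B1OC(C)(C)C(C)(C)O1 (its boron stays only in 24)
Why: Sterically governed iridium-catalysed C–H borylation followed by peroxide oxidation of the C–B bond in the same flask, in which only C4–H of this 1,2,3-trisubstituted arene has no ortho substituent, so the third oxygen enters para to the methyl group.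

Step 12
Reactants: 25 3,5-dimethoxy-4-methylphenol
Product: 26 1-(6-hydroxy-2,4-dimethoxy-3-methylphenyl)ethan-1-one
Conditions: Ac2O, BF3·OEt2, 80 °C; H2O
Reagents that add atoms: acetic anhydride, CC(=O)OC(C)=O
Why: BF3-promoted Friedel–Crafts C-acetylation (Fries-type) of a phloroglucinol ether, in which the two free ring positions are equivalent by symmetry and ortho to the hydroxyl, the para position is blocked by methyl, and the chelated ketone resists a second acylation.

Step 13
Reactants: 22 flavone aldehyde; 26 1-(6-hydroxy-2,4-dimethoxy-3-methylphenyl)ethan-1-one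
Product: 27 (E)-3-(4-(benzyloxy)-3-{7-(benzyloxy)-2-[4-(benzyloxy)phenyl]-5-ethoxy-4-oxo-4H-chromen-8-yl}phenyl)-1-(6-hydroxy-2,4-dimethoxy-3-methylphenyl)prop-2-en-1-one
Conditions: KOH (50% aq), EtOH/THF, rt; 1 M HCl to pH 5
Reagents that add atoms: none
Why: Claisen–Schmidt condensation, in which the enolate of 26 adds to the non-enolisable aldehyde and E1cB dehydration gives the thermodynamically preferred (E)-enone, while the fully O-alkylated flavone of unit 2 has no acidic proton and tolerates hydroxide at room temperature.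

Step 14
Reactants: 27 chalcone
Product: 29 2-(4-(benzyloxy)-3-{7-(benzyloxy)-2-[4-(benzyloxy)phenyl]-5-ethoxy-4-oxo-4H-chromen-8-yl}phenyl)-5,7-dimethoxy-6-methyl-4H-chromen-4-one, via flavanone 28 (not isolated)
Conditions: I2 (20 mol %), DMSO, 130 °C
Reagents that add atoms: none
Why: Iodine/DMSO oxidative cyclisation of a 2'-hydroxychalcone, in which oxa-Michael closure through the only free hydroxyl gives flavanone 28 (its racemic C2 is lost again), iodine dehydrogenates it by α-iodination and loss of HI, DMSO re-oxidises HI, and the methyl cap on O5(1) forces the 6-methyl rather than the 8-methyl flavone.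

Step 15
Reactants: 29 protected biflavone
Product: 30 target, 8-[2-hydroxy-5-(5-hydroxy-7-methoxy-6-methyl-4-oxo-4H-chromen-2-yl)phenyl]-5,7-dihydroxy-2-(4-hydroxyphenyl)-4H-chromen-4-one
Conditions: BCl3 (1 M in CH2Cl2, excess), C6HMe5, CH2Cl2, −78 °C → rt; H2O
Reagents that add atoms: none
Why: Lewis-acid ether cleavage, in which BCl3 with pentamethylbenzene as cation scavenger removes the three benzyl ethers in the cold and, on warming, boron chelation between each C4 carbonyl and its peri C5 oxygen activates only the C5(1) methyl and C5(2) ethyl ethers toward chloride, so the unchelated C7(1) methoxy group stays.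

## Compound list

1 | methyl 5-formyl-2-hydroxybenzoate | COC(=O)c1cc(C=O)ccc1O | starting material
2 | methyl 2-(benzyloxy)-5-formylbenzoate | COC(=O)c1cc(C=O)ccc1OCc1ccccc1 | intermediate
3 | methyl 2-(benzyloxy)-5-(1,3-dioxolan-2-yl)benzoate | COC(=O)c1cc(C2OCCO2)ccc1OCc1ccccc1 | intermediate
4 | lithium 1-[2-(benzyloxy)-5-(1,3-dioxolan-2-yl)phenyl]-2,2-dibromoethen-1-olate (not isolated) | [Li+].[O-]C(=C(Br)Br)c1cc(C2OCCO2)ccc1OCc1ccccc1 | intermediate
5 | lithium 2-[2-(benzyloxy)-5-(1,3-dioxolan-2-yl)phenyl]ethyn-1-olate (not isolated) | [Li+].[O-]C#Cc1cc(C2OCCO2)ccc1OCc1ccccc1 | intermediate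
6 | [2-(benzyloxy)-5-(1,3-dioxolan-2-yl)phenyl]ethynyl triisopropylsilyl ether | CC(C)[Si](C(C)C)(C(C)C)OC#Cc1cc(C2OCCO2)ccc1OCc1ccccc1 | intermediate
7 | 3-ethoxycyclobut-2-en-1-one | CCOC1=CC(=O)C1 | starting material
8 | 3-ethoxybuta-1,3-dien-1-one, vinylketene (not isolated) | CCOC(=C)C=C=O | intermediate
9 | rac-2-[2-(benzyloxy)-5-(1,3-dioxolan-2-yl)phenyl]-4-(1-ethoxyethenyl)-3-(triisopropylsilyloxy)cyclobut-2-en-1-one (not isolated) | CCOC(=C)C1C(=O)C(c2cc(C3OCCO3)ccc2OCc2ccccc2)=C1O[Si](C(C)C)(C(C)C)C(C)C | intermediate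
10 | (3E)-2-[2-(benzyloxy)-5-(1,3-dioxolan-2-yl)phenyl]-5-ethoxy-3-(triisopropylsilyloxy)hexa-1,3,5-trien-1-one (not isolated) | CCOC(=C)/C=C(O[Si](C(C)C)(C(C)C)C(C)C)\C(=C=O)c1cc(C2OCCO2)ccc1OCc1ccccc1 | intermediate
11 | 2-[2-(benzyloxy)-5-(1,3-dioxolan-2-yl)phenyl]-5-ethoxy-3-(triisopropylsilyloxy)cyclohexa-2,4-dien-1-one (not isolated) | CCOC1=CC(O[Si](C(C)C)(C(C)C)C(C)C)=C(c2cc(C3OCCO3)ccc2OCc2ccccc2)C(=O)C1 | intermediate
12 | 2-[2-(benzyloxy)-5-(1,3-dioxolan-2-yl)phenyl]-5-ethoxy-3-(triisopropylsilyloxy)phenol | CCOc1cc(O)c(-c2cc(C3OCCO3)ccc2OCc2ccccc2)c(O[Si](C(C)C)(C(C)C)C(C)C)c1 | intermediate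
13 | 2-[2-(benzyloxy)-5-(1,3-dioxolan-2-yl)phenyl]-5-ethoxy-6-(hydroxymethyl)-3-(triisopropylsilyloxy)phenol (not isolated, present as its magnesium salt) | CCOc1cc(O[Si](C(C)C)(C(C)C)C(C)C)c(-c2cc(C3OCCO3)ccc2OCc2ccccc2)c(O)c1CO | intermediate
14 | 3-[2-(benzyloxy)-5-(1,3-dioxolan-2-yl)phenyl]-6-ethoxy-2-hydroxy-4-(triisopropylsilyloxy)benzaldehyde | CCOc1cc(O[Si](C(C)C)(C(C)C)C(C)C)c(-c2cc(C3OCCO3)ccc2OCc2ccccc2)c(O)c1C=O | intermediate
15 | 1-(benzyloxy)-4-ethynylbenzene | C#Cc1ccc(OCc2ccccc2)cc1 | starting material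
16 | lithium [4-(benzyloxy)phenyl]acetylide (not isolated) | [Li]C#Cc1ccc(OCc2ccccc2)cc1 | intermediate
17 | rac-1-{3-[2-(benzyloxy)-5-(1,3-dioxolan-2-yl)phenyl]-6-ethoxy-2-hydroxy-4-(triisopropylsilyloxy)phenyl}-3-[4-(benzyloxy)phenyl]prop-2-yn-1-ol | CCOc1cc(O[Si](C(C)C)(C(C)C)C(C)C)c(-c2cc(C3OCCO3)ccc2OCc2ccccc2)c(O)c1C(O)C#Cc1ccc(OCc2ccccc2)cc1 | intermediate
18 | 1-{3-[2-(benzyloxy)-5-(1,3-dioxolan-2-yl)phenyl]-6-ethoxy-2-hydroxy-4-(triisopropylsilyloxy)phenyl}-3-[4-(benzyloxy)phenyl]prop-2-yn-1-one | CCOc1cc(O[Si](C(C)C)(C(C)C)C(C)C)c(-c2cc(C3OCCO3)ccc2OCc2ccccc2)c(O)c1C(=O)C#Cc1ccc(OCc2ccccc2)cc1 | intermediate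
19 | 8-[2-(benzyloxy)-5-(1,3-dioxolan-2-yl)phenyl]-2-[4-(benzyloxy)phenyl]-5-ethoxy-7-(triisopropylsilyloxy)-4H-chromen-4-one | CCOc1cc(O[Si](C(C)C)(C(C)C)C(C)C)c(-c2cc(C3OCCO3)ccc2OCc2ccccc2)c2oc(-c3ccc(OCc4ccccc4)cc3)cc(=O)c12 | intermediate
20 | cesium 8-[2-(benzyloxy)-5-(1,3-dioxolan-2-yl)phenyl]-2-[4-(benzyloxy)phenyl]-5-ethoxy-4-oxo-4H-chromen-7-olate (not isolated) | CCOc1cc([O-])c(-c2cc(C3OCCO3)ccc2OCc2ccccc2)c2oc(-c3ccc(OCc4ccccc4)cc3)cc(=O)c12.[Cs+] | intermediate
21 | 7-(benzyloxy)-8-[2-(benzyloxy)-5-(1,3-dioxolan-2-yl)phenyl]-2-[4-(benzyloxy)phenyl]-5-ethoxy-4H-chromen-4-one | CCOc1cc(OCc2ccccc2)c(-c2cc(C3OCCO3)ccc2OCc2ccccc2)c2oc(-c3ccc(OCc4ccccc4)cc3)cc(=O)c12 | intermediate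
22 | 4-(benzyloxy)-3-{7-(benzyloxy)-2-[4-(benzyloxy)phenyl]-5-ethoxy-4-oxo-4H-chromen-8-yl}benzaldehyde | CCOc1cc(OCc2ccccc2)c(-c2cc(C=O)ccc2OCc2ccccc2)c2oc(-c3ccc(OCc4ccccc4)cc3)cc(=O)c12 | intermediate
23 | 2,6-dimethoxytoluene | COc1cccc(OC)c1C | starting material
24 | 2-(3,5-dimethoxy-4-methylphenyl)-4,4,5,5-tetramethyl-1,3,2-dioxaborolane (not isolated) | COc1cc(B2OC(C)(C)C(C)(C)O2)cc(OC)c1C | intermediate
25 | 3,5-dimethoxy-4-methylphenol | COc1cc(O)cc(OC)c1C | intermediate
26 | 1-(6-hydroxy-2,4-dimethoxy-3-methylphenyl)ethan-1-one | COc1cc(O)c(C(C)=O)c(OC)c1C | intermediate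
27 | (E)-3-(4-(benzyloxy)-3-{7-(benzyloxy)-2-[4-(benzyloxy)phenyl]-5-ethoxy-4-oxo-4H-chromen-8-yl}phenyl)-1-(6-hydroxy-2,4-dimethoxy-3-methylphenyl)prop-2-en-1-one | COc1cc(O)c(C(=O)/C=C/c2ccc(OCc3ccccc3)c(-c3c(OCc4ccccc4)cc(OCC)c4c(=O)cc(-c5ccc(OCc6ccccc6)cc5)oc34)c2)c(OC)c1C | intermediate
28 | rac-2-(4-(benzyloxy)-3-{7-(benzyloxy)-2-[4-(benzyloxy)phenyl]-5-ethoxy-4-oxo-4H-chromen-8-yl}phenyl)-5,7-dimethoxy-6-methylchroman-4-one (not isolated) | COc1cc2OC(c3ccc(OCc4ccccc4)c(-c4c(OCc5ccccc5)cc(OCC)c5c(=O)cc(-c6ccc(OCc7ccccc7)cc6)oc45)c3)CC(=O)c2c(OC)c1C | intermediate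
29 | 2-(4-(benzyloxy)-3-{7-(benzyloxy)-2-[4-(benzyloxy)phenyl]-5-ethoxy-4-oxo-4H-chromen-8-yl}phenyl)-5,7-dimethoxy-6-methyl-4H-chromen-4-one | COc1cc2oc(-c3ccc(OCc4ccccc4)c(-c4c(OCc5ccccc5)cc(OCC)c5c(=O)cc(-c6ccc(OCc7ccccc7)cc6)oc45)c3)cc(=O)c2c(OC)c1C | intermediate
30 | 8-[2-hydroxy-5-(5-hydroxy-7-methoxy-6-methyl-4-oxo-4H-chromen-2-yl)phenyl]-5,7-dihydroxy-2-(4-hydroxyphenyl)-4H-chromen-4-one (CNP0113589.0) | COc1cc2oc(-c3ccc(O)c(-c4c(O)cc(O)c5c(=O)cc(-c6ccc(O)cc6)oc45)c3)cc(=O)c2c(O)c1C | target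

## Step count and risks

Total steps: 15. Longest linear sequence: 13 (steps 1–10, then 13–15). Steps 11–12 form the side branch.

**Risk 1, step 4 (benzannulation).**
- What may go wrong:
  - The donor-stabilised cyclobutenone may open too slowly at temperatures the siloxyalkyne tolerates, so that thermal silyl migration to a silylketene and self-condensation of the ketene compete.
  - The ortho-substituted aryl group may slow the [2+2] addition.
  - Surplus ketene may acylate the product phenol.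
- Fallback: form the C3'(1)–C8(2) bond by Suzuki–Miyaura coupling of two finished flavones. It sets out from acetophenone 26 and comes back at protected biflavone 29.
- Unit 1 half:
  - Compound 26 is condensed with commercial 4-(benzyloxy)-3-bromobenzaldehyde (KOH, EtOH, rt) to (E)-3-[4-(benzyloxy)-3-bromophenyl]-1-(6-hydroxy-2,4-dimethoxy-3-methylphenyl)prop-2-en-1-one F1.
  - I2 (cat.) in DMSO at 130 °C converts this into 2-[4-(benzyloxy)-3-bromophenyl]-5,7-dimethoxy-6-methyl-4H-chromen-4-one F2.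
  - Miyaura borylation (B2pin2, PdCl2(dppf), KOAc, dioxane, 90 °C) gives 2-[4-(benzyloxy)-3-(4,4,5,5-tetramethyl-1,3,2-dioxaborolan-2-yl)phenyl]-5,7-dimethoxy-6-methyl-4H-chromen-4-one F3.
- Unit 2 half:
  - Commercial apigenin is benzylated on O7 and O4' (BnBr, K2CO3, DMF; the chelated 5-OH stays free) to 7-(benzyloxy)-2-[4-(benzyloxy)phenyl]-5-hydroxy-4H-chromen-4-one F4.
  - Ethylation on O5 (EtI, K2CO3, DMF, 60 °C) gives 7-(benzyloxy)-2-[4-(benzyloxy)phenyl]-5-ethoxy-4H-chromen-4-one F5.
  - Iodination at C8, the position favoured in fully alkylated 5,7-dioxygenated flavones (I2, AgO2CCF3, CH2Cl2), gives 7-(benzyloxy)-2-[4-(benzyloxy)phenyl]-5-ethoxy-8-iodo-4H-chromen-4-one F6.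
- Coupling of F3 with F6 (Pd(OAc)2, SPhos, K3PO4, toluene/H2O, 100 °C) gives 29.

**Risk 2, step 3 (ynolate formation and O-silylation).**
- What may go wrong:
  - Surplus alkyllithium may metalate the benzylic CH2 of the aryl benzyl ether, leading to Wittig rearrangement.
  - Addition of LiCHBr2 to the ortho-alkoxy ester may stay incomplete.
  - The silyl triflate may open the dioxolane, or silylate carbon to give a silylketene.
- Fallback: reach the same ynolate by oxidising a lithium acetylide, which needs only one equivalent of strong base. It sets out from ester 3 and comes back at siloxyalkyne 6, passing through ynolate 5.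
  - Ester 3 is reduced (LiAlH4, THF, 0 °C) to [2-(benzyloxy)-5-(1,3-dioxolan-2-yl)phenyl]methanol F7.
  - Oxidation (MnO2, CH2Cl2) gives 2-(benzyloxy)-5-(1,3-dioxolan-2-yl)benzaldehyde F8.
  - Homologation with the Ohira–Bestmann reagent (K2CO3, MeOH, rt) gives 2-[4-(benzyloxy)-3-ethynylphenyl]-1,3-dioxolane F9.
  - Deprotonation (n-BuLi, 1.0 equiv, THF, −78 °C) and oxygen transfer from lithium tert-butyl peroxide (t-BuOOH, LiN(SiMe3)2, −78 → 0 °C) give 5, which is capped with i-Pr3SiOTf at −78 °C to give 6.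

**Risk 3, step 15 (global dealkylation).**
- What may go wrong:
  - Chloride attack on the chelated ethyl ether at C5(2) may lag behind the other cleavages.
  - Forcing the reaction may start to erode the C7(1) methoxy group.
  - Benzyl cations may alkylate the electron-rich rings.
- Fallback: split the deprotection into two orthogonal operations. It sets out from 29 and comes back at target 30.
  - Hydrogenolysis (H2, Pd/C, THF/MeOH, rt) removes the three benzyl groups. It gives 5-ethoxy-7-hydroxy-8-[2-hydroxy-5-(5,7-dimethoxy-6-methyl-4-oxo-4H-chromen-2-yl)phenyl]-2-(4-hydroxyphenyl)-4H-chromen-4-one F10.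
  - Chelation-directed dealkylation with MgI2·OEt2 (THF, reflux) follows. Iodide is a far better nucleophile toward the ethyl group, and magnesium binds only the carbonyl/peri-oxygen pairs, so the two C5 ethers are cleaved to give 30.

## Further compounds

F1 | step 4 | (E)-3-[4-(benzyloxy)-3-bromophenyl]-1-(6-hydroxy-2,4-dimethoxy-3-methylphenyl)prop-2-en-1-one | COc1cc(O)c(C(=O)/C=C/c2ccc(OCc3ccccc3)c(Br)c2)c(OC)c1C
F2 | step 4 | 2-[4-(benzyloxy)-3-bromophenyl]-5,7-dimethoxy-6-methyl-4H-chromen-4-one | COc1cc2oc(-c3ccc(OCc4ccccc4)c(Br)c3)cc(=O)c2c(OC)c1C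
F3 | step 4 | 2-[4-(benzyloxy)-3-(4,4,5,5-tetramethyl-1,3,2-dioxaborolan-2-yl)phenyl]-5,7-dimethoxy-6-methyl-4H-chromen-4-one | COc1cc2oc(-c3ccc(OCc4ccccc4)c(B4OC(C)(C)C(C)(C)O4)c3)cc(=O)c2c(OC)c1C
F4 | step 4 | 7-(benzyloxy)-2-[4-(benzyloxy)phenyl]-5-hydroxy-4H-chromen-4-one | O=c1cc(-c2ccc(OCc3ccccc3)cc2)oc2cc(OCc3ccccc3)cc(O)c12
F5 | step 4 | 7-(benzyloxy)-2-[4-(benzyloxy)phenyl]-5-ethoxy-4H-chromen-4-one | CCOc1cc(OCc2ccccc2)cc2oc(-c3ccc(OCc4ccccc4)cc3)cc(=O)c12
F6 | step 4 | 7-(benzyloxy)-2-[4-(benzyloxy)phenyl]-5-ethoxy-8-iodo-4H-chromen-4-one | CCOc1cc(OCc2ccccc2)c(I)c2oc(-c3ccc(OCc4ccccc4)cc3)cc(=O)c12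
F7 | step 3 | [2-(benzyloxy)-5-(1,3-dioxolan-2-yl)phenyl]methanol | OCc1cc(C2OCCO2)ccc1OCc1ccccc1
F8 | step 3 | 2-(benzyloxy)-5-(1,3-dioxolan-2-yl)benzaldehyde | O=Cc1cc(C2OCCO2)ccc1OCc1ccccc1
F9 | step 3 | 2-[4-(benzyloxy)-3-ethynylphenyl]-1,3-dioxolane | C#Cc1cc(C2OCCO2)ccc1OCc1ccccc1
F10 | step 15 | 5-ethoxy-7-hydroxy-8-[2-hydroxy-5-(5,7-dimethoxy-6-methyl-4-oxo-4H-chromen-2-yl)phenyl]-2-(4-hydroxyphenyl)-4H-chromen-4-one | COc1cc2oc(-c3ccc(O)c(-c4c(O)cc(OCC)c5c(=O)cc(-c6ccc(O)cc6)oc45)c3)cc(=O)c2c(OC)c1C
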